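The synthesis builds the benzene ring and the pyran ring of the isochroman half (primed locants) together from a furan and an alkyne. The structural feature used is the C8' phenol that sits beside ring-fusion carbon C8a' and peri to the C1'H2–O2' bridge, which is the pattern a furan–yne phenol synthesis delivers. In one gold-catalysed operation C4a'–C8a' and C7'–C8' are formed and the furan oxygen moves to C8'. The precursor is a tetrasubstituted 3-acyloxyfuran that carries the (2R,3R) propargyl ether side chain at one α-carbon and, through a CH2 link at the other, the bis-MOM (3R,4S)-isochromanone that is later unveiled as the quinone methide half.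

Key step: step 18

Remark: the target is written as its 8-oxo-6-hydroxy quinone methide tautomer; unprimed locants refer to that half (carried as the isochromanone), primed locants to the isochroman half. Compounds 12 and 14 are taken as purchasable. The furan oxygen is carried as an acetate and not as a silyl ether; the reason is given at step 18.

**Part A – furanone**

Step 1
Reactants: 1 methyl (R)-3-hydroxybutanoate
Product: 2 methyl (2R,3R)-3-hydroxy-2-methylbutanoate
Conditions: LiN(i-Pr)2 (2.2 equiv), THF, −78 → −20 °C; MeI, DMPU, −78 → 0 °C; aq. NH4Cl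
Reagents that add atoms: iodomethane (CI)
Why: Fráter–Seebach alkylation, in which the lithium-chelated alkoxide enolate is methylated on the face opposite the C3 methyl group, so the new C2 centre should be set anti to the existing carbinol centre.

Step 2
Reactants: 2 methyl (2R,3R)-3-hydroxy-2-methylbutanoate; 3 propargyl bromide
Product: 4 methyl (2R,3R)-2-methyl-3-(prop-2-yn-1-yloxy)butanoate
Conditions: Ag2O, 4 Å molecular sieves, Et2O, rt → reflux, dark
Reagents that add atoms: none
Why: Silver-oxide-mediated Williamson etherification activates the bromide without forming a free alkoxide, so the β-hydroxy ester should neither eliminate, retro-aldolise nor epimerise.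

Step 3
Reactants: 4 methyl (2R,3R)-2-methyl-3-(prop-2-yn-1-yloxy)butanoate
Product: 5 (2R,3R)-2-methyl-3-(prop-2-yn-1-yloxy)butanal
Conditions: i-Bu2AlH (1.1 equiv), CH2Cl2, −78 °C; aq. potassium sodium tartrate; used crude
Reagents that add atoms: none
Why: Partial ester reduction, in which the aluminium hemiacetal is stable at −78 °C and releases the aldehyde only on work-up, so the α-centre should survive.

Step 4
Reactants: 6 1-hydroxybutan-2-one
Product: 7 1-[(tert-butyldimethylsilyl)oxy]butan-2-one
Conditions: TBSCl, imidazole, CH2Cl2, 0 °C → rt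
Reagents that add atoms: tert-butyldimethylsilyl chloride (CC(C)(C)[Si](C)(C)Cl)
Why: Routine silylation of a primary alcohol, which blocks the hydroxyl group and shields the adjacent CH2 for the enolisation in step 5.

Step 5
Reactants: 7 1-[(tert-butyldimethylsilyl)oxy]butan-2-one; 5 (2R,3R)-2-methyl-3-(prop-2-yn-1-yloxy)butanal
Product: 8 (5S,6R)-1-[(tert-butyldimethylsilyl)oxy]-4-hydroxy-3,5-dimethyl-6-(prop-2-yn-1-yloxy)heptan-2-one (C3 and C4 epimers)
Conditions: 7 (1.2 equiv), LiN(i-Pr)2, THF, −78 °C; then 5, −78 °C; aq. NH4Cl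
Reagents that add atoms: none
Why: Kinetic lithium enolate aldol addition, in which deprotonation should occur at the ethyl CH2 away from the hindered silyloxy-bearing carbon, and the two new stereocentres need no control because both are erased in steps 6 and 7.

Step 6
Reactants: 8 aldol adduct
Product: 9 (5R,6R)-1-[(tert-butyldimethylsilyl)oxy]-3,5-dimethyl-6-(prop-2-yn-1-yloxy)heptane-2,4-dione
Conditions: Dess–Martin periodinane, CH2Cl2, 0 °C → rt
Reagents that add atoms: none
Why: Dess–Martin oxidation of the β-hydroxy ketone is essentially neutral, so the 1,3-diketone should form without loss of the propargyloxy group or of the C5 configuration.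

Step 7
Reactants: 9 silyloxy diketone
Product: 11 4-methyl-5-[(2R,3R)-3-(prop-2-yn-1-yloxy)butan-2-yl]furan-3(2H)-one, via hydroxy diketone 10 (not isolated)
Conditions: 2 M aq. HCl, THF, rt
Reagents that add atoms: none
Why: Acid removes the silyl group, and the freed primary alcohol adds to the distal ketone (5-exo-trig hemiketal) and dehydrates, the classical cyclodehydration of α'-hydroxy-1,3-diketones to 3(2H)-furanones.

**Part B – isochromanone benzylic bromide**

Step 8
Reactants: 12 5-bromobenzene-1,3-diol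
Product: 13 1-bromo-3,5-bis(methoxymethoxy)benzene
Conditions: MOMCl, i-Pr2NEt, CH2Cl2, 0 °C → rt
Reagents that add atoms: chloromethyl methyl ether (COCCl)
Why: O-Alkylation of both phenols installs ethers that direct the later ortho-metalation and are removed by dilute acid at the end.

Step 9
Reactants: 13 1-bromo-3,5-bis(methoxymethoxy)benzene; 14 (2S,3S)-2,3-epoxybutane
Product: 15 (2S,3S)-3-[3,5-bis(methoxymethoxy)phenyl]butan-2-ol
Conditions: Mg, THF, 45 °C; then CuI (10 mol %), 14, −30 → 0 °C; aq. NH4Cl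
Reagents that add atoms: none
Why: Copper-catalysed SN2 opening of the C2-symmetric trans-epoxide by the aryl Grignard reagent inverts the attacked carbon, which sets the benzylic centre as S and leaves the carbinol carbon S.

Step 10
Reactants: 15 (2S,3S)-3-[3,5-bis(methoxymethoxy)phenyl]butan-2-ol
Product: 17 (2R,3S)-3-[3,5-bis(methoxymethoxy)phenyl]butan-2-ol, via nitrobenzoate ester 16 (not isolated)
Conditions: 4-nitrobenzoic acid, PPh3, DIAD, THF, 0 °C → rt; then K2CO3, MeOH, rt
Reagents that add atoms: 4-nitrobenzoic acid (O=C(O)c1ccc(cc1)[N+](=O)[O-])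
Why: Mitsunobu esterification replaces the activated carbinol oxygen with inversion (S → R), and methanolysis by acyl–oxygen cleavage keeps the new configuration, which gives the trans C3/C4 relationship of the later lactone.

Step 11
Reactants: 17 (2R,3S)-3-[3,5-bis(methoxymethoxy)phenyl]butan-2-ol
Product: 19 (2R,3S)-3-[4-(hydroxymethyl)-3,5-bis(methoxymethoxy)phenyl]butan-2-ol, via aryl aldehyde 18 (not isolated)
Conditions: n-BuLi (2.3 equiv), THF, 0 °C; DMF, −78 → 0 °C; then MeOH, NaBH4, 0 °C; aq. NH4Cl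
Reagents that add atoms: N,N-dimethylformamide (CN(C)C=O)
Why: Directed ortho-metalation should occur at the one ring position flanked by both MOM ethers (the future C7), and formylation with in-situ borohydride reduction gives the benzylic alcohol.

Step 12
Reactants: 19 benzylic alcohol diol
Product: 20 (2R,3S)-3-[2,6-dibromo-4-(hydroxymethyl)-3,5-bis(methoxymethoxy)phenyl]butan-2-ol
Conditions: NBS (2.05 equiv), MeCN, 0 °C
Reagents that add atoms: N-bromosuccinimide (O=C1CCC(=O)N1Br)
Why: Electrophilic aromatic bromination fills the only two remaining ring positions, each para to one MOM ether and ortho to the other.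

Step 13
Reactants: 20 dibromide
Product: 21 (2R,3S)-3-[2-bromo-4-(hydroxymethyl)-3,5-bis(methoxymethoxy)-6-methylphenyl]butan-2-ol
Conditions: n-BuLi (3.05 equiv), THF, −78 °C; MeI, −78 °C; aq. NH4Cl
Reagents that add atoms: iodomethane (CI)
Why: After deprotonation of both hydroxyl groups a single bromine–lithium exchange should occur (the two bromines are equivalent and the aryllithium resists a second exchange), and the aryllithium is methylated far faster than the lithium alkoxides.

Step 14
Reactants: 21 bromo methyl diol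
Product: 23 (3R,4S)-7-(hydroxymethyl)-6,8-bis(methoxymethoxy)-3,4,5-trimethyl-3,4-dihydro-1H-isochromen-1-one, via hydroxy acid 22 (not isolated)
Conditions: n-BuLi (3.05 equiv), THF, −78 °C; CO2, −78 → 0 °C; 1 M HCl to pH 4, 0 °C; then EDC·HCl, DMAP (cat.), CH2Cl2, rt
Reagents that add atoms: carbon dioxide (O=C=O)
Why: Bromine–lithium exchange and carboxylation place the acid ortho to the side chain, and carbodiimide lactonisation of the δ-hydroxy acid goes by acyl substitution, so both stereocentres stay as set in steps 9 and 10.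

Step 15
Reactants: 23 hydroxymethyl lactone
Product: 24 (3R,4S)-7-(bromomethyl)-6,8-bis(methoxymethoxy)-3,4,5-trimethyl-3,4-dihydro-1H-isochromen-1-one
Conditions: CBr4, PPh3, CH2Cl2, 0 °C; used at once
Reagents that add atoms: tetrabromomethane (BrC(Br)(Br)Br)
Why: Appel bromination converts the primary benzylic alcohol under neutral conditions that the MOM ethers and the lactone should tolerate.

**Part C – union, key step and endgame**

Step 16
Reactants: 11 4-methyl-5-[(2R,3R)-3-(prop-2-yn-1-yloxy)butan-2-yl]furan-3(2H)-one; 24 benzylic bromide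
Product: 25 2-{[(3R,4S)-6,8-bis(methoxymethoxy)-3,4,5-trimethyl-1-oxo-3,4-dihydro-1H-isochromen-7-yl]methyl}-4-methyl-5-[(2R,3R)-3-(prop-2-yn-1-yloxy)butan-2-yl]furan-3(2H)-one (both C2 epimers)
Conditions: 11, LiN(SiMe3)2 (1.05 equiv), THF, −78 °C; then 24, −78 → −30 °C
Reagents that add atoms: none
Why: Enolate alkylation, in which kinetic deprotonation of a 3(2H)-furanone occurs at C2 to give the aromatic 3-furanolate and its lithium salt is C-alkylated by the reactive benzylic bromide; the new C2 centre is not controlled and disappears in step 17.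

Step 17
Reactants: 25 2-benzylfuranone
Product: 26 2-{[(3R,4S)-6,8-bis(methoxymethoxy)-3,4,5-trimethyl-1-oxo-3,4-dihydro-1H-isochromen-7-yl]methyl}-4-methyl-5-[(2R,3R)-3-(prop-2-yn-1-yloxy)butan-2-yl]furan-3-yl acetate
Conditions: LiN(SiMe3)2 (1.1 equiv), THF, −78 °C; Ac2O, −78 → 0 °C
Reagents that add atoms: acetic anhydride (CC(=O)OC(C)=O)
Why: O-Acylation of the furanolate by the hard anhydride gives the enol acetate, driven by aromatisation to the furan.

Step 18
Reactants: 26 3-acetoxyfuran propargyl ether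
Product: 28 (3R,4S)-7-{[(3R,4S)-6,8-bis(methoxymethoxy)-3,4,5-trimethyl-1-oxo-3,4-dihydro-1H-isochromen-7-yl]methyl}-8-hydroxy-3,4,5-trimethyl-3,4-dihydro-1H-isochromen-6-yl acetate, via arene oxide 27 (not isolated)
Conditions: AuCl3 (5 mol %), MeCN, rt
Reagents that add atoms: none
Why: Gold-catalysed furan–yne phenol synthesis, established for alkyl- and aryl-substituted furans with this four-atom C–C–O–C tether but not yet run on a 3-oxygenated furan: the gold-bound terminal alkyne is attacked by the methyl-bearing C4=C5 bond of the furan at the tether-bearing carbon to give a cyclopropyl gold carbene, the furan C5–O bond opens to a dienone carbene, the ketone oxygen adds to the carbene carbon, and the oxepine closes to arene oxide 27, which opens to the phenol. The pyran ring closes in the 6-exo-dig mode (C4a'–C8a'), helped by the two methyl-bearing tether carbons, and the benzene ring closes by 6π electrocyclisation of the oxepine (C7'–C8'). No stereocentre is created and the two centres in the tether are not touched. The step needs the oxide to open at C7'–O, so that the former alkyne CH (C8') keeps the oxygen and loses its proton; C7' is fully substituted and the cation formed is tertiary at C7', C5' and C8a'. For this reason the furan oxygen is an acetate: a strong donor such as a silyl ether on C6' would push the oxide open at C8'–O, leave the oxygen on quaternary C7' and invite silyl transfer to it.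

Step 19
Reactants: 28 phenol acetate lactone
Product: 29 (3R,4S)-7-{[(3R,4S)-1-hydroxy-6,8-bis(methoxymethoxy)-3,4,5-trimethyl-3,4-dihydro-1H-isochromen-7-yl]methyl}-3,4,5-trimethyl-3,4-dihydro-1H-isochromene-6,8-diol (lactol C1 epimers)
Conditions: i-Bu2AlH (6 equiv), CH2Cl2, −78 °C; aq. potassium sodium tartrate
Reagents that add atoms: none
Why: Aluminium hydride reduction at −78 °C stops the aryl lactone at the lactol stage (stable cyclic aluminium hemiacetal) and cleaves the aryl acetate in the same operation.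

Step 20
Reactants: 29 bis-MOM lactol
Product: 31 dicitrinone I, via tetrahydroxy lactol 30 (not isolated)
Conditions: 3 M aq. HCl, THF, 40 °C
Reagents that add atoms: none
Why: Acid hydrolysis removes both MOM ethers, and the 6,8-dihydroxy lactol then ionises at C1 and loses water to the conjugated, hydrogen-bonded quinone methide, the stable form of citrinin-type hemiacetals, without touching C3, C4, C3' or C4'.

**Compound list**

1 | methyl (R)-3-hydroxybutanoate | C[C@@H](O)CC(=O)OC | starting material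
2 | methyl (2R,3R)-3-hydroxy-2-methylbutanoate | C[C@@H](O)[C@@H](C)C(=O)OC | intermediate
3 | propargyl bromide (3-bromoprop-1-yne) | C#CCBr | starting material
4 | methyl (2R,3R)-2-methyl-3-(prop-2-yn-1-yloxy)butanoate | C#CCO[C@H](C)[C@@H](C)C(=O)OC | intermediate
5 | (2R,3R)-2-methyl-3-(prop-2-yn-1-yloxy)butanal | C#CCO[C@H](C)[C@@H](C)C=O | intermediate
6 | 1-hydroxybutan-2-one | CCC(=O)CO | starting material
7 | 1-[(tert-butyldimethylsilyl)oxy]butan-2-one | CCC(=O)CO[Si](C)(C)C(C)(C)C | intermediate
8 | (5S,6R)-1-[(tert-butyldimethylsilyl)oxy]-4-hydroxy-3,5-dimethyl-6-(prop-2-yn-1-yloxy)heptan-2-one (C3 and C4 epimers) | C#CCO[C@H](C)[C@@H](C)C(O)C(C)C(=O)CO[Si](C)(C)C(C)(C)C | intermediate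
9 | (5R,6R)-1-[(tert-butyldimethylsilyl)oxy]-3,5-dimethyl-6-(prop-2-yn-1-yloxy)heptane-2,4-dione | C#CCO[C@H](C)[C@@H](C)C(=O)C(C)C(=O)CO[Si](C)(C)C(C)(C)C | intermediate
10 | (5R,6R)-1-hydroxy-3,5-dimethyl-6-(prop-2-yn-1-yloxy)heptane-2,4-dione | C#CCO[C@H](C)[C@@H](C)C(=O)C(C)C(=O)CO | intermediate
11 | 4-methyl-5-[(2R,3R)-3-(prop-2-yn-1-yloxy)butan-2-yl]furan-3(2H)-one | C#CCO[C@H](C)[C@@H](C)C1=C(C)C(=O)CO1 | intermediate
12 | 5-bromobenzene-1,3-diol | Oc1cc(O)cc(Br)c1 | starting material
13 | 1-bromo-3,5-bis(methoxymethoxy)benzene | COCOc1cc(Br)cc(OCOC)c1 | intermediate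
14 | (2S,3S)-2,3-epoxybutane | C[C@@H]1O[C@H]1C | starting material
15 | (2S,3S)-3-[3,5-bis(methoxymethoxy)phenyl]butan-2-ol | C[C@H](O)[C@@H](C)c1cc(OCOC)cc(OCOC)c1 | intermediate
16 | (2R,3S)-3-[3,5-bis(methoxymethoxy)phenyl]butan-2-yl 4-nitrobenzoate | C[C@@H](OC(=O)c1ccc(cc1)[N+](=O)[O-])[C@@H](C)c1cc(OCOC)cc(OCOC)c1 | intermediate
17 | (2R,3S)-3-[3,5-bis(methoxymethoxy)phenyl]butan-2-ol | C[C@@H](O)[C@@H](C)c1cc(OCOC)cc(OCOC)c1 | intermediate
18 | 4-[(2S,3R)-3-hydroxybutan-2-yl]-2,6-bis(methoxymethoxy)benzaldehyde | C[C@@H](O)[C@@H](C)c1cc(OCOC)c(C=O)c(OCOC)c1 | intermediate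
19 | (2R,3S)-3-[4-(hydroxymethyl)-3,5-bis(methoxymethoxy)phenyl]butan-2-ol | C[C@@H](O)[C@@H](C)c1cc(OCOC)c(CO)c(OCOC)c1 | intermediate
20 | (2R,3S)-3-[2,6-dibromo-4-(hydroxymethyl)-3,5-bis(methoxymethoxy)phenyl]butan-2-ol | C[C@@H](O)[C@@H](C)c1c(Br)c(OCOC)c(CO)c(OCOC)c1Br | intermediate
21 | (2R,3S)-3-[2-bromo-4-(hydroxymethyl)-3,5-bis(methoxymethoxy)-6-methylphenyl]butan-2-ol | C[C@@H](O)[C@@H](C)c1c(C)c(OCOC)c(CO)c(OCOC)c1Br | intermediate
22 | 2-[(2S,3R)-3-hydroxybutan-2-yl]-5-(hydroxymethyl)-4,6-bis(methoxymethoxy)-3-methylbenzoic acid | C[C@@H](O)[C@@H](C)c1c(C)c(OCOC)c(CO)c(OCOC)c1C(=O)O | intermediate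
23 | (3R,4S)-7-(hydroxymethyl)-6,8-bis(methoxymethoxy)-3,4,5-trimethyl-3,4-dihydro-1H-isochromen-1-one | OCc1c(OCOC)c(C)c2c(c1OCOC)C(=O)O[C@H](C)[C@H]2C | intermediate
24 | (3R,4S)-7-(bromomethyl)-6,8-bis(methoxymethoxy)-3,4,5-trimethyl-3,4-dihydro-1H-isochromen-1-one | BrCc1c(OCOC)c(C)c2c(c1OCOC)C(=O)O[C@H](C)[C@H]2C | intermediate
25 | 2-{[(3R,4S)-6,8-bis(methoxymethoxy)-3,4,5-trimethyl-1-oxo-3,4-dihydro-1H-isochromen-7-yl]methyl}-4-methyl-5-[(2R,3R)-3-(prop-2-yn-1-yloxy)butan-2-yl]furan-3(2H)-one (C2 epimers) | C#CCO[C@H](C)[C@@H](C)C1=C(C)C(=O)C(Cc2c(OCOC)c(C)c3c(c2OCOC)C(=O)O[C@H](C)[C@H]3C)O1 | intermediate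
26 | 2-{[(3R,4S)-6,8-bis(methoxymethoxy)-3,4,5-trimethyl-1-oxo-3,4-dihydro-1H-isochromen-7-yl]methyl}-4-methyl-5-[(2R,3R)-3-(prop-2-yn-1-yloxy)butan-2-yl]furan-3-yl acetate | C#CCO[C@H](C)[C@@H](C)c1oc(Cc2c(OCOC)c(C)c3c(c2OCOC)C(=O)O[C@H](C)[C@H]3C)c(OC(C)=O)c1C | intermediate
27 | arene oxide of 28: the 7',8'-epoxy-7',8'-dihydro isomer with the oxirane across C7'–C8' (both epoxide faces) | CC(=O)OC1=C(C)C2=C(CO[C@H](C)[C@H]2C)C3OC13Cc1c(OCOC)c(C)c2c(c1OCOC)C(=O)O[C@H](C)[C@H]2C | intermediate
28 | (3R,4S)-7-{[(3R,4S)-6,8-bis(methoxymethoxy)-3,4,5-trimethyl-1-oxo-3,4-dihydro-1H-isochromen-7-yl]methyl}-8-hydroxy-3,4,5-trimethyl-3,4-dihydro-1H-isochromen-6-yl acetate | C(c1c(OCOC)c(C)c2c(c1OCOC)C(=O)O[C@H](C)[C@H]2C)c1c(OC(C)=O)c(C)c2c(c1O)CO[C@H](C)[C@H]2C | intermediate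
29 | (3R,4S)-7-{[(3R,4S)-1-hydroxy-6,8-bis(methoxymethoxy)-3,4,5-trimethyl-3,4-dihydro-1H-isochromen-7-yl]methyl}-3,4,5-trimethyl-3,4-dihydro-1H-isochromene-6,8-diol (C1 epimers) | C(c1c(OCOC)c(C)c2c(c1OCOC)C(O)O[C@H](C)[C@H]2C)c1c(O)c(C)c2c(c1O)CO[C@H](C)[C@H]2C | intermediate
30 | (3R,4S)-7-{[(3R,4S)-6,8-dihydroxy-3,4,5-trimethyl-3,4-dihydro-1H-isochromen-7-yl]methyl}-3,4,5-trimethyl-3,4-dihydro-1H-isochromene-1,6,8-triol (C1 epimers) | C(c1c(O)c(C)c2c(c1O)C(O)O[C@H](C)[C@H]2C)c1c(O)c(C)c2c(c1O)CO[C@H](C)[C@H]2C | intermediate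
31 | dicitrinone I | CC1=C2C(=CO[C@H](C)[C@H]2C)C(=O)C(Cc2c(O)c(C)c3c(c2O)CO[C@H](C)[C@H]3C)=C1O | target

**Step count and risk**

Total: 20 steps. Longest linear sequence: 13 steps (steps 8–20). The furanone branch (steps 1–7) joins at step 16.

The three steps most likely to fail:

1. Step 18. The acyloxy-substituted furan may not capture the gold-activated alkyne, the arene oxide may open toward C8' so that no aromatisation follows, or Lewis-acid traces may strip the enol ester before cyclisation. The fallback gives up the furan route and joins two aromatic halves by electrophilic substitution. It sets out from 17. Monobromination with NBS para to a MOM ether should give (2R,3S)-3-[2-bromo-3,5-bis(methoxymethoxy)phenyl]butan-2-ol F1. Bromine–lithium exchange and methylation (n-BuLi, then MeI) should give (2R,3S)-3-[3,5-bis(methoxymethoxy)-2-methylphenyl]butan-2-ol F2. Methanolic HCl frees (2R,3S)-3-(3,5-dihydroxy-2-methylphenyl)butan-2-ol F3. Oxa-Pictet–Spengler closure with dimethoxymethane and acid gives (3R,4S)-3,4,5-trimethyl-3,4-dihydro-1H-isochromene-6,8-diol F4. Friedel–Crafts benzylation of F4 at C7', its only free ring position, with bromide 24 in hexafluoroisopropanol should give (3R,4S)-7-{[(3R,4S)-6,8-dihydroxy-3,4,5-trimethyl-3,4-dihydro-1H-isochromen-7-yl]methyl}-6,8-bis(methoxymethoxy)-3,4,5-trimethyl-3,4-dihydro-1H-isochromen-1-one F5. Reduction of F5 with i-Bu2AlH at −78 °C comes back to the route at 29.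

2. Step 16. The ambident furanolate may react at oxygen or be alkylated twice after proton transfer, and the electron-rich benzylic bromide may ionise and decompose before it couples. The fallback replaces alkylation by condensation and reduction. It sets out from 23 and 11. Oxidation of 23 with MnO2 should give (3R,4S)-6,8-bis(methoxymethoxy)-3,4,5-trimethyl-1-oxo-3,4-dihydro-1H-isochromene-7-carbaldehyde F6. Aldol condensation of F6 with 11 (piperidinium acetate, toluene) should give 2-{[(3R,4S)-6,8-bis(methoxymethoxy)-3,4,5-trimethyl-1-oxo-3,4-dihydro-1H-isochromen-7-yl]methylidene}-4-methyl-5-[(2R,3R)-3-(prop-2-yn-1-yloxy)butan-2-yl]furan-3(2H)-one F7. Conjugate reduction of the exocyclic enone with zinc dust in acetic acid comes back to the route at 25.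

3. Step 10. Elimination toward the conjugated alkene or incomplete inversion may occur at the hindered secondary carbinol. The fallback replaces displacement by oxidation and reduction. It sets out from 15. Dess–Martin oxidation should give (S)-3-[3,5-bis(methoxymethoxy)phenyl]butan-2-one F8. Reduction with LiBH(s-Bu)3 in THF at −78 °C, with hydride delivered anti to the aryl group under Felkin–Anh control, comes back to the route at 17.

**Further compounds**

F1 | step 18 | (2R,3S)-3-[2-bromo-3,5-bis(methoxymethoxy)phenyl]butan-2-ol | C[C@@H](O)[C@@H](C)c1cc(OCOC)cc(OCOC)c1Br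
F2 | step 18 | (2R,3S)-3-[3,5-bis(methoxymethoxy)-2-methylphenyl]butan-2-ol | C[C@@H](O)[C@@H](C)c1cc(OCOC)cc(OCOC)c1C
F3 | step 18 | (2R,3S)-3-(3,5-dihydroxy-2-methylphenyl)butan-2-ol | C[C@@H](O)[C@@H](C)c1cc(O)cc(O)c1C
F4 | step 18 | (3R,4S)-3,4,5-trimethyl-3,4-dihydro-1H-isochromene-6,8-diol | c1c(O)c(C)c2c(c1O)CO[C@H](C)[C@H]2C
F5 | step 18 | (3R,4S)-7-{[(3R,4S)-6,8-dihydroxy-3,4,5-trimethyl-3,4-dihydro-1H-isochromen-7-yl]methyl}-6,8-bis(methoxymethoxy)-3,4,5-trimethyl-3,4-dihydro-1H-isochromen-1-one | C(c1c(OCOC)c(C)c2c(c1OCOC)C(=O)O[C@H](C)[C@H]2C)c1c(O)c(C)c2c(c1O)CO[C@H](C)[C@H]2C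
F6 | step 16 | (3R,4S)-6,8-bis(methoxymethoxy)-3,4,5-trimethyl-1-oxo-3,4-dihydro-1H-isochromene-7-carbaldehyde | O=Cc1c(OCOC)c(C)c2c(c1OCOC)C(=O)O[C@H](C)[C@H]2C
F7 | step 16 | 2-{[(3R,4S)-6,8-bis(methoxymethoxy)-3,4,5-trimethyl-1-oxo-3,4-dihydro-1H-isochromen-7-yl]methylidene}-4-methyl-5-[(2R,3R)-3-(prop-2-yn-1-yloxy)butan-2-yl]furan-3(2H)-one | C#CCO[C@H](C)[C@@H](C)C1=C(C)C(=O)C(=Cc2c(OCOC)c(C)c3c(c2OCOC)C(=O)O[C@H](C)[C@H]3C)O1
F8 | step 10 | (S)-3-[3,5-bis(methoxymethoxy)phenyl]butan-2-one | CC(=O)[C@@H](C)c1cc(OCOC)cc(OCOC)c1
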